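The plan rests on disconnecting the O1–C2 bond of the dihydrofuran ring B (O1, C2, C3, C3a, C7a). C2 is benzylic to the trimethoxyphenyl ring, whose para methoxy group allows the C2–H bond to be taken away as hydride. The phenol oxygen on C7a then traps the cation. A single oxidation thus makes O1–C2, closes ring B and sets C2 trans to the C3 centre already present. Its substrate is an open-chain (S)-2,3-diarylpropyl pivalate with a free 4-bromophenol unit and one stereocentre, set by auxiliary-controlled enolate benzylation. The C5 bromide then takes the side chain by a Heck reaction, and one hydride reduction delivers the target.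

Key step: step 7

Remark: the SMILES string is read as the trans (2R,3S) isomer with an E alkene, and the four numbered starting materials are taken to be purchasable.

Step 1
Reactants: 1 2-(5-bromo-2-hydroxyphenyl)acetic acid
Product: 3 2-[5-bromo-2-(methoxymethoxy)phenyl]acetic acid, via bis-MOM derivative 2 (not isolated)
Conditions: MOMCl (2.4 equiv), i-Pr2NEt (3 equiv), CH2Cl2, 0 °C → rt; concentrate; LiOH (5 equiv), THF/MeOH/H2O, rt; 1 M HCl to pH 4, 0 °C
Reagents that add atoms: chloromethyl methyl ether (MOMCl), COCCl; lithium hydroxide, [Li+].[OH-]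
Why: Base-mediated O-alkylation (Williamson type) caps the phenol as well as the acid, and saponification then removes only the far more labile methoxymethyl ester, so the phenol stays masked and cannot lactonise onto the activated acid in step 2.

Step 2
Reactants: 3 2-[5-bromo-2-(methoxymethoxy)phenyl]acetic acid; 4 (4S)-4-benzyl-1,3-oxazolidin-2-one
Product: 6 (4S)-4-benzyl-3-{2-[5-bromo-2-(methoxymethoxy)phenyl]acetyl}-1,3-oxazolidin-2-one, via mixed pivalic anhydride 5 (not isolated)
Conditions: pivaloyl chloride (1.05 equiv), Et3N (2.5 equiv), THF, −20 °C; then LiCl (1.1 equiv), 4, −20 °C → rt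
Reagents that add atoms: pivaloyl chloride, CC(C)(C)C(=O)Cl (its acyl group is carried only by intermediate 5)
Why: Mixed-anhydride N-acylation of an oxazolidinone: LiCl and Et3N make the carbamate nitrogen nucleophilic enough to attack the unhindered arylacetyl carbonyl of 5, the tert-butyl group shields the other carbonyl, and the absence of strong base avoids ketene formation from the acidic arylacetyl unit.

Step 3
Reactants: 6 (4S)-4-benzyl-3-{2-[5-bromo-2-(methoxymethoxy)phenyl]acetyl}-1,3-oxazolidin-2-one; 7 3,4,5-trimethoxybenzyl bromide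
Product: 9 (4S)-4-benzyl-3-{(2S)-2-[5-bromo-2-(methoxymethoxy)phenyl]-3-(3,4,5-trimethoxyphenyl)propanoyl}-1,3-oxazolidin-2-one, via sodium Z-enolate 8 (not isolated)
Conditions: NaN(SiMe3)2 (1.1 equiv), THF, −78 °C; then 7 (1.4 equiv), −78 → −40 °C; sat. aq. NH4Cl at −40 °C
Reagents that add atoms: NaN(SiMe3)2, [Na+].C[Si](C)(C)[N-][Si](C)(C)C (its sodium stays only in intermediate 8)
Why: Evans asymmetric alkylation: the sodium-chelated Z-enolate 8 is shielded on one face by the C4 benzyl group of the (S)-auxiliary, so the reactive benzylic bromide enters from the opposite face and sets the (2S) centre that becomes C3 of the target.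

Step 4
Reactants: 9 (4S)-4-benzyl-3-{(2S)-2-[5-bromo-2-(methoxymethoxy)phenyl]-3-(3,4,5-trimethoxyphenyl)propanoyl}-1,3-oxazolidin-2-one
Product: 10 (2S)-2-[5-bromo-2-(methoxymethoxy)phenyl]-3-(3,4,5-trimethoxyphenyl)propan-1-ol
Conditions: LiBH4 (2 equiv), MeOH (2 equiv), Et2O/THF, 0 °C; aq. NH4Cl
Reagents that add atoms: none
Why: Reductive cleavage of the N-acyloxazolidinone with the LiBH4/MeOH reagent: hydride attacks the exocyclic imide carbonyl and the aldehyde released is reduced faster than it can enolise, so the (2S) centre is kept while the aryl bromide, the MOM ether and the methoxy groups are inert.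

Step 5
Reactants: 10 (2S)-2-[5-bromo-2-(methoxymethoxy)phenyl]-3-(3,4,5-trimethoxyphenyl)propan-1-ol
Product: 11 (2S)-2-[5-bromo-2-(methoxymethoxy)phenyl]-3-(3,4,5-trimethoxyphenyl)propyl pivalate
Conditions: pivaloyl chloride (1.3 equiv), Et3N (2 equiv), 4-(dimethylamino)pyridine (cat.), CH2Cl2, 0 °C → rt
Reagents that add atoms: pivaloyl chloride, CC(C)(C)C(=O)Cl
Why: Nucleophile-catalysed esterification of the only free hydroxyl group; the pivalate is chosen because it survives steps 6 to 8, adds bulk next to C3 for the trans closure, stops the cation of step 7 from losing formaldehyde, and falls in the final hydride reduction.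

Step 6
Reactants: 11 (2S)-2-[5-bromo-2-(methoxymethoxy)phenyl]-3-(3,4,5-trimethoxyphenyl)propyl pivalate
Product: 12 (2S)-2-(5-bromo-2-hydroxyphenyl)-3-(3,4,5-trimethoxyphenyl)propyl pivalate
Conditions: conc. HCl (cat.), MeOH, 45 °C
Reagents that add atoms: none
Why: Acid-catalysed transacetalisation moves the CH2 unit of the aryl MOM ether to methanol, whereas the hindered pivalate, the aryl methyl ethers and the non-enolisable stereocentre do not respond to dilute methanolic acid.

Step 7
Reactants: 12 (2S)-2-(5-bromo-2-hydroxyphenyl)-3-(3,4,5-trimethoxyphenyl)propyl pivalate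
Product: 14 [(2R,3S)-5-bromo-2-(3,4,5-trimethoxyphenyl)-2,3-dihydro-1-benzofuran-3-yl]methyl pivalate, via benzylic cation 13 (not isolated)
Conditions: 2,3-dichloro-5,6-dicyano-1,4-benzoquinone (DDQ, 1.1 equiv), powdered 4 Å molecular sieves, CH2Cl2 (0.02 M), 0 °C → rt; aq. NaHCO3 wash
Reagents that add atoms: none
Why: The quinone first associates with the most electron-rich π system of 12, the trimethoxyphenyl ring, and then takes hydride from the CH2 group attached to it, which gives cation 13 with its charge shared by the para methoxy oxygen (an O-methylated para-quinone methide); the phenol oxygen adds to C2 and the hydroquinone anion removes the proton. The closest known reaction type is the DDQ-mediated oxidative C–H cycloetherification of 2-(arylalkyl)phenols at alkoxy-activated benzylic positions, established for flavans and 2-aryl-2,3-dihydrobenzofurans. Ring B closes in the 5-exo-trig mode, because the C2=C(aryl) bond of the quinone-methide form stays outside the new five-membered ring. The new C2 centre is controlled by C3: O1 bonds to the planar cation in the conformer that places the aryl group anti to the bulky CH2OPiv arm, and since the acidic hydroquinone lets the doubly activated C2–O1 bond ionise again, any cis isomer should drain into the more stable trans (2R,3S) ring while C3 is never touched. The step needs site selectivity between two benzylic C–H bonds, as loss of the tertiary C3–H would lead through an ortho-quinone methide to racemic or eliminated material; the substrate secures attack at C2–H by the stronger donor ring next to it, by the bromine para to the phenol oxygen, which also blocks that position, and by the electron-withdrawing acyloxymethyl group on C3. The pivalate further prevents retro-Prins loss of formaldehyde from 13, and high dilution together with a near-stoichiometric charge of oxidant at or below room temperature counters intermolecular arylation and dehydrogenation of 14 to the benzofuran.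

Step 8
Reactants: 14 [(2R,3S)-5-bromo-2-(3,4,5-trimethoxyphenyl)-2,3-dihydro-1-benzofuran-3-yl]methyl pivalate; 15 methyl acrylate
Product: 16 methyl (2E)-3-[(2R,3S)-3-(pivaloyloxymethyl)-2-(3,4,5-trimethoxyphenyl)-2,3-dihydro-1-benzofuran-5-yl]prop-2-enoate
Conditions: Pd(OAc)2 (5 mol %), P(o-tolyl)3 (12 mol %), Et3N (2 equiv), 15 (2 equiv), DMF, 100 °C, sealed vessel
Reagents that add atoms: none
Why: Mizoroki–Heck reaction: zerovalent palladium formed in situ inserts into the C5–Br bond, syn carbopalladation of the acrylate at its unsubstituted terminus and syn β-hydride elimination give the E-cinnamate, and neither stereocentre is touched because neither carries a hydrogen that Et3N can remove.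

Step 9
Reactants: 16 methyl (2E)-3-[(2R,3S)-3-(pivaloyloxymethyl)-2-(3,4,5-trimethoxyphenyl)-2,3-dihydro-1-benzofuran-5-yl]prop-2-enoate
Product: 17 (2E)-3-[(2R,3S)-3-(hydroxymethyl)-2-(3,4,5-trimethoxyphenyl)-2,3-dihydro-1-benzofuran-5-yl]prop-2-en-1-ol
Conditions: i-Bu2AlH (6 equiv), CH2Cl2, −78 → 0 °C; aq. potassium sodium tartrate
Reagents that add atoms: none
Why: Ester reduction with i-Bu2AlH: 1,2-hydride delivery turns the enoate into the E-allylic alcohol without conjugate reduction and the same reagent cleaves the pivalate reductively, so both hydroxyl groups appear in one operation with C2, C3 and the alkene geometry unchanged.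

Compound list
1 | 2-(5-bromo-2-hydroxyphenyl)acetic acid | OC(=O)Cc1cc(Br)ccc1O | starting material
2 | methoxymethyl 2-[5-bromo-2-(methoxymethoxy)phenyl]acetate | COCOC(=O)Cc1cc(Br)ccc1OCOC | intermediate
3 | 2-[5-bromo-2-(methoxymethoxy)phenyl]acetic acid | OC(=O)Cc1cc(Br)ccc1OCOC | intermediate
4 | (4S)-4-benzyl-1,3-oxazolidin-2-one | O=C1N[C@@H](Cc2ccccc2)CO1 | starting material
5 | 2-[5-bromo-2-(methoxymethoxy)phenyl]acetic pivalic anhydride | CC(C)(C)C(=O)OC(=O)Cc1cc(Br)ccc1OCOC | intermediate
6 | (4S)-4-benzyl-3-{2-[5-bromo-2-(methoxymethoxy)phenyl]acetyl}-1,3-oxazolidin-2-one | O=C1OC[C@H](Cc2ccccc2)N1C(=O)Cc1cc(Br)ccc1OCOC | intermediate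
7 | 3,4,5-trimethoxybenzyl bromide | COc1cc(CBr)cc(OC)c1OC | starting material
8 | sodium (Z)-enolate of imide 6 | [Na+].[O-]/C(=C\c1cc(Br)ccc1OCOC)N1C(=O)OC[C@@H]1Cc1ccccc1 | intermediate
9 | (4S)-4-benzyl-3-{(2S)-2-[5-bromo-2-(methoxymethoxy)phenyl]-3-(3,4,5-trimethoxyphenyl)propanoyl}-1,3-oxazolidin-2-one | COc1cc(C[C@H](C(=O)N2C(=O)OC[C@@H]2Cc2ccccc2)c2cc(Br)ccc2OCOC)cc(OC)c1OC | intermediate
10 | (2S)-2-[5-bromo-2-(methoxymethoxy)phenyl]-3-(3,4,5-trimethoxyphenyl)propan-1-ol | COc1cc(C[C@H](CO)c2cc(Br)ccc2OCOC)cc(OC)c1OC | intermediate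
11 | (2S)-2-[5-bromo-2-(methoxymethoxy)phenyl]-3-(3,4,5-trimethoxyphenyl)propyl pivalate | COc1cc(C[C@H](COC(=O)C(C)(C)C)c2cc(Br)ccc2OCOC)cc(OC)c1OC | intermediate
12 | (2S)-2-(5-bromo-2-hydroxyphenyl)-3-(3,4,5-trimethoxyphenyl)propyl pivalate | COc1cc(C[C@H](COC(=O)C(C)(C)C)c2cc(Br)ccc2O)cc(OC)c1OC | intermediate
13 | (2S)-2-(5-bromo-2-hydroxyphenyl)-3-(pivaloyloxy)-1-(3,4,5-trimethoxyphenyl)propan-1-ylium | COc1cc([CH+][C@H](COC(=O)C(C)(C)C)c2cc(Br)ccc2O)cc(OC)c1OC | intermediate
14 | [(2R,3S)-5-bromo-2-(3,4,5-trimethoxyphenyl)-2,3-dihydro-1-benzofuran-3-yl]methyl pivalate (trans) | COc1cc([C@@H]2Oc3ccc(Br)cc3[C@H]2COC(=O)C(C)(C)C)cc(OC)c1OC | intermediate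
15 | methyl acrylate | C=CC(=O)OC | starting material
16 | methyl (2E)-3-[(2R,3S)-3-(pivaloyloxymethyl)-2-(3,4,5-trimethoxyphenyl)-2,3-dihydro-1-benzofuran-5-yl]prop-2-enoate | COc1cc([C@@H]2Oc3ccc(/C=C/C(=O)OC)cc3[C@H]2COC(=O)C(C)(C)C)cc(OC)c1OC | intermediate
17 | (2E)-3-[(2R,3S)-3-(hydroxymethyl)-2-(3,4,5-trimethoxyphenyl)-2,3-dihydro-1-benzofuran-5-yl]prop-2-en-1-ol | COc1cc([C@@H]2Oc3ccc(/C=C/CO)cc3[C@H]2CO)cc(OC)c1OC | target

Total step count: 9. Longest linear sequence: 9 steps (1 → 17); 4, 7 and 15 enter as purchased building blocks.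

Steps most likely to fail

Step 7.
- Hydride abstraction may be too slow, because the para methoxy group is twisted out of conjugation by its two neighbours.
- The oxidant may instead engage the phenol or the C3–H bond, with loss of stereochemical information.
- The ring-closed product may be dehydrogenated further.

The fallback sets out from 3 and returns at 14. It brings in the C2 oxygen by an aldol reaction instead of C–H oxidation and closes the same O1–C2 bond by acid ionisation. Acid 3 is activated as anhydride 5 and coupled with purchased (R)-4-benzyl-1,3-oxazolidin-2-one to the enantiomeric imide F1. The antipodal auxiliary is needed because the non-chelated boron aldol uses the enolate face opposite to that of the chelated alkylation. Enolisation with n-Bu2BOSO2CF3/i-Pr2NEt (CH2Cl2, −78 → 0 °C) and addition to 3,4,5-trimethoxybenzaldehyde should give the Evans syn aldol adduct F2. LiBH4 then releases the 1,3-diol F3. One equivalent of pivaloyl chloride in pyridine at 0 °C acylates the primary hydroxyl group to the monopivalate F4. CF3CO2H in CH2Cl2 at 0 °C ionises the benzylic alcohol, strips the MOM group and lets the oxygen on C7a close ring B under the same C3 control, which gives 14.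

Step 3.
- The hindered, stabilised arylacetyl enolate may alkylate slowly.
- The enolate may decompose by loss of the auxiliary.
- Facial selection may be poor.
- The acidic α-hydrogen of the product may be exchanged by surplus base, with erosion of the new centre.

The fallback sets out from 3 and returns at 9. Double deprotonation of 3 with LiN(i-Pr)2 (2.2 equiv, THF, −78 → 0 °C) gives a far more nucleophilic carboxylate enolate, and its benzylation with 7 should give the racemic 2,3-diarylpropanoic acid F5. Pivaloyl chloride/Et3N converts it to the racemic mixed anhydride F6. Coupling with 4 (LiCl, Et3N) gives 9 together with its (2R) epimer F7. The two diastereomers are parted by chromatography or crystallisation, so the stereocentre comes from a separation and not from facial selection. F7 can be equilibrated with a mild amine base and separated again.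

Step 4.
- With the crowded α,β-diaryl acyl group, hydride may attack the ring carbonyl of the auxiliary and open it.
- The transient α-aryl aldehyde may enolise before it is reduced.

The fallback sets out from 9 and returns at 10. LiOH/H2O2 (THF/H2O, 0 °C, Na2SO3 quench) cleaves even hindered imides at the exocyclic carbonyl and should give the (2S)-carboxylic acid F8. BH3·THF (0 °C → rt) then reduces the acid to 10 without a free aldehyde under basic conditions and without touching the aryl bromide or the MOM ether.

Further compounds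
F1 | step 7 | (4R)-4-benzyl-3-{2-[5-bromo-2-(methoxymethoxy)phenyl]acetyl}-1,3-oxazolidin-2-one | O=C1OC[C@@H](Cc2ccccc2)N1C(=O)Cc1cc(Br)ccc1OCOC
F2 | step 7 | (4R)-4-benzyl-3-{(2R,3R)-2-[5-bromo-2-(methoxymethoxy)phenyl]-3-hydroxy-3-(3,4,5-trimethoxyphenyl)propanoyl}-1,3-oxazolidin-2-one | COc1cc([C@H](O)[C@H](C(=O)N2C(=O)OC[C@H]2Cc2ccccc2)c2cc(Br)ccc2OCOC)cc(OC)c1OC
F3 | step 7 | (1R,2S)-2-[5-bromo-2-(methoxymethoxy)phenyl]-1-(3,4,5-trimethoxyphenyl)propane-1,3-diol | COc1cc([C@H](O)[C@H](CO)c2cc(Br)ccc2OCOC)cc(OC)c1OC
F4 | step 7 | (2S,3R)-2-[5-bromo-2-(methoxymethoxy)phenyl]-3-hydroxy-3-(3,4,5-trimethoxyphenyl)propyl pivalate | COc1cc([C@H](O)[C@H](COC(=O)C(C)(C)C)c2cc(Br)ccc2OCOC)cc(OC)c1OC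
F5 | step 3 | racemic 2-[5-bromo-2-(methoxymethoxy)phenyl]-3-(3,4,5-trimethoxyphenyl)propanoic acid | COc1cc(CC(C(=O)O)c2cc(Br)ccc2OCOC)cc(OC)c1OC
F6 | step 3 | racemic 2-[5-bromo-2-(methoxymethoxy)phenyl]-3-(3,4,5-trimethoxyphenyl)propanoic pivalic anhydride | COc1cc(CC(C(=O)OC(=O)C(C)(C)C)c2cc(Br)ccc2OCOC)cc(OC)c1OC
F7 | step 3 | (4S)-4-benzyl-3-{(2R)-2-[5-bromo-2-(methoxymethoxy)phenyl]-3-(3,4,5-trimethoxyphenyl)propanoyl}-1,3-oxazolidin-2-one | COc1cc(C[C@@H](C(=O)N2C(=O)OC[C@@H]2Cc2ccccc2)c2cc(Br)ccc2OCOC)cc(OC)c1OC
F8 | step 4 | (2S)-2-[5-bromo-2-(methoxymethoxy)phenyl]-3-(3,4,5-trimethoxyphenyl)propanoic acid | COc1cc(C[C@H](C(=O)O)c2cc(Br)ccc2OCOC)cc(OC)c1OC
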